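**Plan**

1. Retrosynthesis: the two MOM ethers come off last. Ring C is cut at C3–C4, so that C4 becomes a formyl group on ring A and C2=C3 an aryl enol ether. The enol ether is cut at C2=C3 (C3 is the methylene of a titanium methylidene) to an aryl ester, and the ester O1–C2 bond leads back to a ring A salicyl fragment and a ring B chromene acid.
2. Forward: ring A (from 2,4-dihydroxybenzaldehyde) is prenylated at the carbon between its two oxygens. Ring B with its fused pyran is taken intact from 7-methoxy-2,2-dimethyl-2H-chromene and functionalised at C6. The fragments are joined at O1–C2 (ester), C3 is added by methylenation, and ring C is closed last.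
3. Enabling feature: O1 sits on ring A ortho to the carbon bearing C4, C2 is fully substituted (O1 and ring B) and C3 is a terminal CH2. A formyl C–H at C4 can therefore add across C2=C3 with hydrogen to C2 and the acyl carbon to C3, which is exactly the chroman-4-one ring.
4. Stereochemistry: the only stereocentre, C2, is created in the ring closure from an achiral precursor under control of a chiral diphosphine on rhodium. The closure is neutral, so the base-induced ring opening that racemises flavanones is avoided, and only one mild acid step follows.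

Key step: step 13

Assumption: one enantiomer of Me-DuPhos is taken to direct the hydride to the Re face of C2 (which gives 2S); whichever does so is the one used.

**Route**

Step 1
Reactants: 1 2,4-dihydroxybenzaldehyde
Product: 2 2,4-dihydroxy-3-(3-methylbut-2-en-1-yl)benzaldehyde
Conditions: prenyl bromide (1.0 equiv), KOH (10% aq.), 0 °C → rt
Reagents that add atoms: 1-bromo-3-methylbut-2-ene (prenyl bromide), CC(C)=CCBr
Why: Nuclear C-prenylation of the phenoxide in water, where hydrogen bonding to the phenoxide oxygens steers the allylic bromide to carbon and C3, flanked by both oxygens, is the most nucleophilic ring position, so the 3-prenyl isomer is expected as the main C-alkylation product in modest yield.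

Step 2
Reactants: 2 2,4-dihydroxy-3-(3-methylbut-2-en-1-yl)benzaldehyde
Product: 3 2-hydroxy-4-(methoxymethoxy)-3-(3-methylbut-2-en-1-yl)benzaldehyde
Conditions: MOMCl (1.1 equiv), K2CO3, acetone, 0 °C → rt
Reagents that add atoms: chloromethyl methyl ether, COCCl
Why: Williamson-type MOM protection in which the 2-OH is held in a hydrogen bond to the formyl oxygen, so only the 4-OH should be alkylated under K2CO3.

Step 3
Reactants: 3 2-hydroxy-4-(methoxymethoxy)-3-(3-methylbut-2-en-1-yl)benzaldehyde
Product: 4 2-(hydroxymethyl)-5-(methoxymethoxy)-6-(3-methylbut-2-en-1-yl)phenol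
Conditions: NaBH4, MeOH/THF, 0 °C; aq. NH4Cl work-up kept near neutral
Reagents that add atoms: none
Why: Borohydride reduction parks C4 at the alcohol level, because a free formyl group would not survive the later titanium methylidene; the electron-rich salicyl alcohol is handled without acid.

Step 4
Reactants: 4 2-(hydroxymethyl)-5-(methoxymethoxy)-6-(3-methylbut-2-en-1-yl)phenol
Product: 5 2-{[(tert-butyldimethylsilyl)oxy]methyl}-5-(methoxymethoxy)-6-(3-methylbut-2-en-1-yl)phenol
Conditions: TBSCl (1.05 equiv), imidazole, CH2Cl2, 0 °C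
Reagents that add atoms: tert-butyldimethylsilyl chloride, CC(C)(C)[Si](C)(C)Cl
Why: Selective silylation, in which the primary alcohol is expected to react faster than the phenol flanked by two ortho substituents, leaving that phenol free as the future O1.

Step 5
Reactants: 6 7-methoxy-2,2-dimethyl-2H-chromene
Product: 8 7-methoxy-2,2-dimethyl-2H-chromene-6-carbaldehyde, via iminium salt 7 (not isolated)
Conditions: POCl3, DMF, 0 → 50 °C; then H2O, 0 °C → rt
Reagents that add atoms: N,N-dimethylformamide, CN(C)C=O; water, O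
Why: Vilsmeier–Haack formylation at C6, which is para to the ring oxygen, ortho to the methoxy group and less hindered than C8 between the two oxygens, followed by hydrolysis of the iminium salt on aqueous work-up.

Step 6
Reactants: 8 7-methoxy-2,2-dimethyl-2H-chromene-6-carbaldehyde
Product: 9 7-hydroxy-2,2-dimethyl-2H-chromene-6-carbaldehyde
Conditions: BCl3 (1.2 equiv), CH2Cl2, −78 → 0 °C; then cold H2O
Reagents that add atoms: none
Why: Chelation-controlled ether cleavage, in which BCl3 bridges the formyl oxygen and the ortho methoxy oxygen so that only this methyl ether is cleaved, at a temperature the chromene double bond should tolerate.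

Step 7
Reactants: 9 7-hydroxy-2,2-dimethyl-2H-chromene-6-carbaldehyde
Product: 10 7-(methoxymethoxy)-2,2-dimethyl-2H-chromene-6-carbaldehyde
Conditions: NaH, THF/DMF, 0 °C; MOMCl, 0 °C → rt
Reagents that add atoms: chloromethyl methyl ether, COCCl
Why: MOM protection of the hydrogen-bonded phenol, which needs full deprotonation by NaH before alkylation.

Step 8
Reactants: 10 7-(methoxymethoxy)-2,2-dimethyl-2H-chromene-6-carbaldehyde
Product: 11 7-(methoxymethoxy)-2,2-dimethyl-2H-chromene-6-carboxylic acid
Conditions: NaClO2, NaH2PO4, 2-methylbut-2-ene (excess), t-BuOH/H2O, rt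
Reagents that add atoms: sodium chlorite, [Na+].[O-]Cl=O
Why: Pinnick oxidation of the aldehyde at buffered pH, with the alkene scavenger taking up hypochlorous acid so that the chromene double bond and the MOM ether should remain intact.

Step 9
Reactants: 5 2-{[(tert-butyldimethylsilyl)oxy]methyl}-5-(methoxymethoxy)-6-(3-methylbut-2-en-1-yl)phenol; 11 7-(methoxymethoxy)-2,2-dimethyl-2H-chromene-6-carboxylic acid
Product: 12 2-{[(tert-butyldimethylsilyl)oxy]methyl}-5-(methoxymethoxy)-6-(3-methylbut-2-en-1-yl)phenyl 7-(methoxymethoxy)-2,2-dimethyl-2H-chromene-6-carboxylate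
Conditions: DCC, DMAP (cat.), CH2Cl2, 0 °C → rt
Reagents that add atoms: none
Why: Steglich esterification joins O1 to C2 by carbodiimide activation and DMAP acyl transfer, avoiding an acid chloride that would attack the ortho MOM ether.

Step 10
Reactants: 12 2-{[(tert-butyldimethylsilyl)oxy]methyl}-5-(methoxymethoxy)-6-(3-methylbut-2-en-1-yl)phenyl 7-(methoxymethoxy)-2,2-dimethyl-2H-chromene-6-carboxylate
Product: 13 6-{1-[2-{[(tert-butyldimethylsilyl)oxy]methyl}-5-(methoxymethoxy)-6-(3-methylbut-2-en-1-yl)phenoxy]ethenyl}-7-(methoxymethoxy)-2,2-dimethyl-2H-chromene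
Conditions: Cp2Ti(μ-CH2)(μ-Cl)AlMe2 (Tebbe reagent, 1.5 equiv), pyridine (cat.), THF/toluene, −40 °C → rt; dilute aq. NaOH quench, basic alumina
Reagents that add atoms: Tebbe reagent Cp2Ti(μ-CH2)(μ-Cl)AlMe2, C[Al-]1(C)C[Ti]([Cl+]1)(C1C=CC=C1)C1C=CC=C1
Why: Tebbe methylenation of an ester, a transformation established for aryl benzoates, in which [2+2] addition of the titanium methylidene to the ester carbonyl and cycloreversion driven by the Ti=O bond deliver C3 as the terminal CH2 of the 1-aryl-1-aryloxyethene, with pyridine and basic isolation protecting the acid-labile enol ether.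

Step 11
Reactants: 13 6-{1-[2-{[(tert-butyldimethylsilyl)oxy]methyl}-5-(methoxymethoxy)-6-(3-methylbut-2-en-1-yl)phenoxy]ethenyl}-7-(methoxymethoxy)-2,2-dimethyl-2H-chromene
Product: 14 [4-(methoxymethoxy)-2-({1-[7-(methoxymethoxy)-2,2-dimethyl-2H-chromen-6-yl]ethenyl}oxy)-3-(3-methylbut-2-en-1-yl)phenyl]methanol
Conditions: Bu4NF (1.1 equiv), THF, 0 °C; aq. NaHCO3 work-up
Reagents that add atoms: none
Why: Fluoride-driven Si–O cleavage under basic conditions, which the enol ether and the MOM ethers should tolerate; the alcohol is carried on without acid contact so that it does not add to the neighbouring enol ether.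

Step 12
Reactants: 14 [4-(methoxymethoxy)-2-({1-[7-(methoxymethoxy)-2,2-dimethyl-2H-chromen-6-yl]ethenyl}oxy)-3-(3-methylbut-2-en-1-yl)phenyl]methanol
Product: 15 4-(methoxymethoxy)-2-({1-[7-(methoxymethoxy)-2,2-dimethyl-2H-chromen-6-yl]ethenyl}oxy)-3-(3-methylbut-2-en-1-yl)benzaldehyde
Conditions: MnO2 (activated, excess), CH2Cl2, rt
Reagents that add atoms: none
Why: Manganese dioxide oxidation is selective for the benzylic alcohol and runs at neutral pH, so the enol ether, the chromene and the prenyl group should be untouched.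

Step 13
Reactants: 15 4-(methoxymethoxy)-2-({1-[7-(methoxymethoxy)-2,2-dimethyl-2H-chromen-6-yl]ethenyl}oxy)-3-(3-methylbut-2-en-1-yl)benzaldehyde
Product: 16 (2S)-7-(methoxymethoxy)-2-[7-(methoxymethoxy)-2,2-dimethyl-2H-chromen-6-yl]-8-(3-methylbut-2-en-1-yl)-2,3-dihydro-4H-chromen-4-one
Conditions: [Rh(nbd)2]BF4 (nbd = norbornadiene, 5 mol %), Me-DuPhos (5.5 mol %, enantiomer chosen for the 2S configuration of 16), activated with H2 then purged with Ar; 15, CH2Cl2, 4 Å molecular sieves, 25 → 40 °C
Reagents that add atoms: none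
Why: Proposed new method: oxidative addition of the formyl C–H bond to the cationic monovalent rhodium diphosphine centre, coordination of the C2=C3 enol ether, hydride migration to C2 with rhodium bound to the terminal C3, and C4–C3 reductive elimination should give the chromanone and return the catalyst. The closest known reaction type is the rhodium-catalysed enantioselective intramolecular hydroacylation of 1,1-disubstituted alkenes in 2-(1-substituted vinyl)benzaldehydes and 2-(2-substituted allyl)benzaldehydes, which gives 3-substituted indanones and tetralones; here the benzylic CH2 of the allyl series is replaced by the ether oxygen O1, which also removes the alkene isomerisation pathway. Ring C is closed in a formal 6-endo-trig mode through a seven-membered acyl alkyl rhodacycle. The C2 stereocentre is controlled by the C2-symmetric diphosphine, which selects the enol ether face that receives the hydride (Re face of C2 for 2S) during insertion and reductive elimination. The step needs hydride delivery to C2 and not to C3 (which would close a five-membered benzofuranone), secured by the 1,1-disubstitution of C2 that disfavours a tertiary alkyl rhodium; it needs reductive elimination to outrun decarbonylation, helped by the rigid ortho arrangement on ring A; and it needs chemoselectivity over the prenyl and chromene alkenes, which cannot reach the acyl rhodium centre in a ring of comparable size.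

Step 14
Reactants: 16 (2S)-7-(methoxymethoxy)-2-[7-(methoxymethoxy)-2,2-dimethyl-2H-chromen-6-yl]-8-(3-methylbut-2-en-1-yl)-2,3-dihydro-4H-chromen-4-one
Product: 17 (2S)-7-hydroxy-2-(7-hydroxy-2,2-dimethyl-2H-chromen-6-yl)-8-(3-methylbut-2-en-1-yl)-2,3-dihydro-4H-chromen-4-one
Conditions: HCl (2 M in MeOH), MeOH/THF, 0 °C → rt
Reagents that add atoms: none
Why: Acid-catalysed transacetalisation of both aryl MOM ethers to dimethoxymethane under conditions mild enough that the prenyl group, the chromene double bond and the C2–O1 bond should not be attacked, so the 2S configuration is expected to be retained.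

**Compound list**

1 | 2,4-dihydroxybenzaldehyde | O=Cc1ccc(O)cc1O | starting material
2 | 2,4-dihydroxy-3-(3-methylbut-2-en-1-yl)benzaldehyde | O=Cc1ccc(O)c(CC=C(C)C)c1O | intermediate
3 | 2-hydroxy-4-(methoxymethoxy)-3-(3-methylbut-2-en-1-yl)benzaldehyde | O=Cc1ccc(OCOC)c(CC=C(C)C)c1O | intermediate
4 | 2-(hydroxymethyl)-5-(methoxymethoxy)-6-(3-methylbut-2-en-1-yl)phenol | OCc1ccc(OCOC)c(CC=C(C)C)c1O | intermediate
5 | 2-{[(tert-butyldimethylsilyl)oxy]methyl}-5-(methoxymethoxy)-6-(3-methylbut-2-en-1-yl)phenol | CC(C)(C)[Si](C)(C)OCc1ccc(OCOC)c(CC=C(C)C)c1O | intermediate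
6 | 7-methoxy-2,2-dimethyl-2H-chromene | COc1ccc2C=CC(C)(C)Oc2c1 | starting material
7 | [(7-methoxy-2,2-dimethyl-2H-chromen-6-yl)methylidene]dimethyliminium dichlorophosphate | COc1cc2OC(C)(C)C=Cc2cc1C=[N+](C)C.[O-]P(=O)(Cl)Cl | intermediate
8 | 7-methoxy-2,2-dimethyl-2H-chromene-6-carbaldehyde | COc1cc2OC(C)(C)C=Cc2cc1C=O | intermediate
9 | 7-hydroxy-2,2-dimethyl-2H-chromene-6-carbaldehyde | Oc1cc2OC(C)(C)C=Cc2cc1C=O | intermediate
10 | 7-(methoxymethoxy)-2,2-dimethyl-2H-chromene-6-carbaldehyde | COCOc1cc2OC(C)(C)C=Cc2cc1C=O | intermediate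
11 | 7-(methoxymethoxy)-2,2-dimethyl-2H-chromene-6-carboxylic acid | COCOc1cc2OC(C)(C)C=Cc2cc1C(=O)O | intermediate
12 | 2-{[(tert-butyldimethylsilyl)oxy]methyl}-5-(methoxymethoxy)-6-(3-methylbut-2-en-1-yl)phenyl 7-(methoxymethoxy)-2,2-dimethyl-2H-chromene-6-carboxylate | CC(C)(C)[Si](C)(C)OCc1ccc(OCOC)c(CC=C(C)C)c1OC(=O)c1cc2C=CC(C)(C)Oc2cc1OCOC | intermediate
13 | 6-{1-[2-{[(tert-butyldimethylsilyl)oxy]methyl}-5-(methoxymethoxy)-6-(3-methylbut-2-en-1-yl)phenoxy]ethenyl}-7-(methoxymethoxy)-2,2-dimethyl-2H-chromene | CC(C)(C)[Si](C)(C)OCc1ccc(OCOC)c(CC=C(C)C)c1OC(=C)c1cc2C=CC(C)(C)Oc2cc1OCOC | intermediate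
14 | [4-(methoxymethoxy)-2-({1-[7-(methoxymethoxy)-2,2-dimethyl-2H-chromen-6-yl]ethenyl}oxy)-3-(3-methylbut-2-en-1-yl)phenyl]methanol | OCc1ccc(OCOC)c(CC=C(C)C)c1OC(=C)c1cc2C=CC(C)(C)Oc2cc1OCOC | intermediate
15 | 4-(methoxymethoxy)-2-({1-[7-(methoxymethoxy)-2,2-dimethyl-2H-chromen-6-yl]ethenyl}oxy)-3-(3-methylbut-2-en-1-yl)benzaldehyde | O=Cc1ccc(OCOC)c(CC=C(C)C)c1OC(=C)c1cc2C=CC(C)(C)Oc2cc1OCOC | intermediate
16 | (2S)-7-(methoxymethoxy)-2-[7-(methoxymethoxy)-2,2-dimethyl-2H-chromen-6-yl]-8-(3-methylbut-2-en-1-yl)-2,3-dihydro-4H-chromen-4-one | CC(C)=CCc1c(OCOC)ccc2c1O[C@H](c1cc3c(cc1OCOC)OC(C)(C)C=C3)CC2=O | intermediate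
17 | (2S)-7-hydroxy-2-(7-hydroxy-2,2-dimethyl-2H-chromen-6-yl)-8-(3-methylbut-2-en-1-yl)-2,3-dihydro-4H-chromen-4-one | CC(C)=CCc1c(O)ccc2c1O[C@H](c1cc3c(cc1O)OC(C)(C)C=C3)CC2=O | target

**Count**

Total steps: 14. Longest linear sequence: 10 steps (steps 1–4 or 5–8, then 9–14).

**Steps most likely to fail**

Step 13 (proposed new method). The closure may fail through decarbonylation at the acyl rhodium stage, through hydride delivery to the terminal carbon with five-membered closure, through poor facial selectivity, or through acid-promoted hydrolysis of the enol ether by the cationic catalyst. The fallback closes ring C at O1–C2 by known chemistry, sets out from 3 and 10 and returns at 16. Aldehyde 3 is treated with MeMgBr (3 equiv, THF, 0 °C) to give racemic 2-(1-hydroxyethyl)-5-(methoxymethoxy)-6-(3-methylbut-2-en-1-yl)phenol F1. MnO2 in CH2Cl2 oxidises it to 1-[2-hydroxy-4-(methoxymethoxy)-3-(3-methylbut-2-en-1-yl)phenyl]ethan-1-one F2. Claisen–Schmidt condensation of F2 with aldehyde 10 (KOH, EtOH/H2O, rt) gives (2E)-1-[2-hydroxy-4-(methoxymethoxy)-3-(3-methylbut-2-en-1-yl)phenyl]-3-[7-(methoxymethoxy)-2,2-dimethyl-2H-chromen-6-yl]prop-2-en-1-one F3. NaOAc in refluxing EtOH cyclises it by oxa-Michael addition to racemic 7-(methoxymethoxy)-2-[7-(methoxymethoxy)-2,2-dimethyl-2H-chromen-6-yl]-8-(3-methylbut-2-en-1-yl)-2,3-dihydro-4H-chromen-4-one F4. Asymmetric transfer hydrogenation under kinetic resolution (RuCl(p-cymene)[(R,R)-TsDPEN], HCO2H/Et3N, stopped near half conversion) is expected to reduce the 2R ketone to (2R,4R)-7-(methoxymethoxy)-2-[7-(methoxymethoxy)-2,2-dimethyl-2H-chromen-6-yl]-8-(3-methylbut-2-en-1-yl)-3,4-dihydro-2H-chromen-4-ol F5 and to leave the 2S ketone 16, which is separated and carried into step 14.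

Step 10. The methylenation may stall at the doubly ortho-substituted ester, the Lewis-acidic aluminium component may cleave a MOM ether, or the enol ether may hydrolyse during isolation. The fallback makes C2=C3 by elimination after ether formation instead of by carbonyl olefination, sets out from 10 and 5 and returns at 13. Addition of (phenylsulfanyl)methyllithium (thioanisole, n-BuLi, DABCO, THF, 0 → −78 °C) to aldehyde 10 gives racemic 1-[7-(methoxymethoxy)-2,2-dimethyl-2H-chromen-6-yl]-2-(phenylsulfanyl)ethan-1-ol F6. Mitsunobu etherification of F6 with phenol 5 (PPh3, DIAD, toluene), with opening of the episulfonium ion at the benzylic carbon, gives racemic tert-butyl{[4-(methoxymethoxy)-2-{1-[7-(methoxymethoxy)-2,2-dimethyl-2H-chromen-6-yl]-2-(phenylsulfanyl)ethoxy}-3-(3-methylbut-2-en-1-yl)phenyl]methoxy}dimethylsilane F7. Oxidation with NaIO4 (MeOH/H2O, 0 °C) gives the sulfoxide tert-butyl{[2-{2-(benzenesulfinyl)-1-[7-(methoxymethoxy)-2,2-dimethyl-2H-chromen-6-yl]ethoxy}-4-(methoxymethoxy)-3-(3-methylbut-2-en-1-yl)phenyl]methoxy}dimethylsilane F8 as a mixture of diastereomers. Thermal syn-elimination (toluene, NaHCO3, 110 °C), which can only take the benzylic hydrogen, should give enol ether 13.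

Step 1. The alkylation may go to oxygen, to C5 or twice, so the wanted 3-prenyl compound may be obtained in too low a yield. The fallback brings the prenyl group in by sigmatropic rearrangement instead of direct C-alkylation, sets out from 1 and returns at 2. Zerovalent palladium catalysis (Pd(PPh3)4, tert-butyl 2-methylbut-3-en-2-yl carbonate, THF, 0 °C) should etherify the non-chelated 4-OH to 2-hydroxy-4-[(2-methylbut-3-en-2-yl)oxy]benzaldehyde F9. Aromatic Claisen rearrangement (N,N-diethylaniline, 180 °C) then moves the allyl unit with inversion to C3, the ortho position favoured by the chelated 2-hydroxy carbonyl unit, and gives 2.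

**Further compounds**

F1 | step 13 | 2-(1-hydroxyethyl)-5-(methoxymethoxy)-6-(3-methylbut-2-en-1-yl)phenol (racemic) | CC(O)c1ccc(OCOC)c(CC=C(C)C)c1O
F2 | step 13 | 1-[2-hydroxy-4-(methoxymethoxy)-3-(3-methylbut-2-en-1-yl)phenyl]ethan-1-one | CC(=O)c1ccc(OCOC)c(CC=C(C)C)c1O
F3 | step 13 | (2E)-1-[2-hydroxy-4-(methoxymethoxy)-3-(3-methylbut-2-en-1-yl)phenyl]-3-[7-(methoxymethoxy)-2,2-dimethyl-2H-chromen-6-yl]prop-2-en-1-one | COCOc1ccc(C(=O)/C=C/c2cc3C=CC(C)(C)Oc3cc2OCOC)c(O)c1CC=C(C)C
F4 | step 13 | 7-(methoxymethoxy)-2-[7-(methoxymethoxy)-2,2-dimethyl-2H-chromen-6-yl]-8-(3-methylbut-2-en-1-yl)-2,3-dihydro-4H-chromen-4-one (racemic) | CC(C)=CCc1c(OCOC)ccc2c1OC(c1cc3c(cc1OCOC)OC(C)(C)C=C3)CC2=O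
F5 | step 13 | (2R,4R)-7-(methoxymethoxy)-2-[7-(methoxymethoxy)-2,2-dimethyl-2H-chromen-6-yl]-8-(3-methylbut-2-en-1-yl)-3,4-dihydro-2H-chromen-4-ol | CC(C)=CCc1c(OCOC)ccc2c1O[C@@H](c1cc3c(cc1OCOC)OC(C)(C)C=C3)C[C@H]2O
F6 | step 10 | 1-[7-(methoxymethoxy)-2,2-dimethyl-2H-chromen-6-yl]-2-(phenylsulfanyl)ethan-1-ol (racemic) | COCOc1cc2OC(C)(C)C=Cc2cc1C(O)CSc1ccccc1
F7 | step 10 | tert-butyl{[4-(methoxymethoxy)-2-{1-[7-(methoxymethoxy)-2,2-dimethyl-2H-chromen-6-yl]-2-(phenylsulfanyl)ethoxy}-3-(3-methylbut-2-en-1-yl)phenyl]methoxy}dimethylsilane (racemic) | CC(C)(C)[Si](C)(C)OCc1ccc(OCOC)c(CC=C(C)C)c1OC(CSc1ccccc1)c1cc2C=CC(C)(C)Oc2cc1OCOC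
F8 | step 10 | tert-butyl{[2-{2-(benzenesulfinyl)-1-[7-(methoxymethoxy)-2,2-dimethyl-2H-chromen-6-yl]ethoxy}-4-(methoxymethoxy)-3-(3-methylbut-2-en-1-yl)phenyl]methoxy}dimethylsilane (mixture of diastereomers) | CC(C)(C)[Si](C)(C)OCc1ccc(OCOC)c(CC=C(C)C)c1OC(CS(=O)c1ccccc1)c1cc2C=CC(C)(C)Oc2cc1OCOC
F9 | step 1 | 2-hydroxy-4-[(2-methylbut-3-en-2-yl)oxy]benzaldehyde | O=Cc1ccc(OC(C)(C)C=C)cc1O
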